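**Plan**
1. Retrosynthesis (chroman numbering O1–C8a, side chain C1'–C12'): the C6 phenol is masked as its methyl ether, the dihydropyran ring is opened at the aryl ether bond O1–C8a, the side chain is cut at C5'–C6', and the arene is detached at C4–C4a.
2. Enabling feature: C2 with O1 and its methyl, C3, C4, C1'–C5' and the 4'-methyl form the intact C10–O skeleton of (R)-linalool. C8a lies para to the C6 oxygen, between C4a and the C8 methyl, so a bromine can be placed there and the dihydropyran ring closed without breaking the C2–O bond.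
3. Forward order: C4–C4a (hydroboration/Suzuki), oxidation at C5', hydrogenation to set C4', bromination at C8a, C5'–C6' (copper-catalyzed Grignard coupling), then the only ring closure (O1–C8a, palladium), then O-demethylation.
4. Stereochemistry: C2 (R) comes from (R)-linalool and C8' from (R)-citronellol (the descriptor reads 8'S in the target only because the 11',12'-alkene changes the CIP ranking). C4' (R) is set by Ru–BINAP hydrogenation of an (E)-allylic alcohol.

Key step: step 8

Assumption 1: commercial (R)-linalool and (R)-citronellol are taken to be of high enantiomeric purity, since their configurations pass unchanged into C2 and C8'.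
Assumption 2: Ru(OAc)2[(S)-BINAP] is taken to add hydrogen to the same face, relative to the carbon bearing the coordinating group, as in geraniol → (R)-citronellol and tiglic acid → (S)-2-methylbutanoic acid. That face gives the required (2S)-alcohol; the (R)-BINAP complex would be used instead if a model substrate showed the opposite sense.

**Step 1**
Reactants: 1 (R)-linalool; 2 1-bromo-3-methoxy-5-methylbenzene
Product: 4 (3R)-1-(3-methoxy-5-methylphenyl)-3,7-dimethyloct-6-en-3-ol, via B-alkyl-9-BBN adduct 3 (not isolated)
Conditions: 9-BBN (2.2 equiv), THF, 0 °C to rt; then 2, PdCl2(dppf) (3 mol %), 3 M aq NaOH, THF, 65 °C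
Reagents that add atoms: none
Why: 9-BBN should add anti-Markovnikov to the monosubstituted vinyl group only (the trisubstituted alkene is too hindered, and the excess covers any O-borylation of the carbinol), and the primary alkylborane should then undergo B-alkyl Suzuki–Miyaura coupling with the aryl bromide to form C4–C4a without touching the carbinol stereocenter.

**Step 2**
Reactants: 4 (3R)-1-(3-methoxy-5-methylphenyl)-3,7-dimethyloct-6-en-3-ol
Product: 5 (2E,6R)-8-(3-methoxy-5-methylphenyl)-2,6-dimethyloct-2-ene-1,6-diol
Conditions: SeO2 (0.5 equiv), t-BuOOH (2 equiv), salicylic acid (0.1 equiv), CH2Cl2, rt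
Reagents that add atoms: selenium dioxide, O=[Se]=O (delivers the oxygen); tert-butyl hydroperoxide, CC(C)(C)OO (re-oxidant from which that oxygen ultimately comes)
Why: Sharpless-type catalytic SeO2 allylic oxidation (ene reaction followed by a [2,3]-sigmatropic shift) should attack the gem-dimethyl end of the trisubstituted alkene and oxidize the methyl trans to the chain, giving the (E)-allylic alcohol as is established for linalool and geranyl derivatives.

**Step 3**
Reactants: 5 (2E,6R)-8-(3-methoxy-5-methylphenyl)-2,6-dimethyloct-2-ene-1,6-diol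
Product: 6 (2S,6R)-8-(3-methoxy-5-methylphenyl)-2,6-dimethyloctane-1,6-diol
Conditions: Ru(OAc)2[(S)-BINAP] (1 mol %), H2 (100 atm), MeOH, rt
Reagents that add atoms: none
Why: In this Noyori hydroxyl-directed asymmetric hydrogenation the primary allylic hydroxyl binds ruthenium and the (S)-BINAP ligand should select the Re face of the hydroxymethyl-bearing alkene carbon for syn addition of H2, creating the (2S) center (the future 4'R) under catalyst control, with no influence expected from the remote tertiary carbinol.

**Step 4**
Reactants: 6 (2S,6R)-8-(3-methoxy-5-methylphenyl)-2,6-dimethyloctane-1,6-diol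
Product: 7 (2S,6R)-8-(2-bromo-5-methoxy-3-methylphenyl)-2,6-dimethyloctane-1,6-diol
Conditions: NBS (1.05 equiv), MeCN, 0 °C, dark
Reagents that add atoms: N-bromosuccinimide, O=C1CCC(=O)N1Br
Why: Electrophilic aromatic bromination of an anisole with NBS in acetonitrile should go para to the methoxy group, here the future C8a between the two alkyl substituents, and it is placed at this stage because the molecule contains no alkene that NBS could attack.

**Step 5**
Reactants: 7 (2S,6R)-8-(2-bromo-5-methoxy-3-methylphenyl)-2,6-dimethyloctane-1,6-diol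
Product: 8 (2S,6R)-8-(2-bromo-5-methoxy-3-methylphenyl)-6-hydroxy-2,6-dimethyloctyl 4-methylbenzenesulfonate
Conditions: TsCl (1.2 equiv), Et3N, DMAP (cat.), CH2Cl2, 0 °C
Reagents that add atoms: 4-methylbenzenesulfonyl chloride, Cc1ccc(cc1)S(Cl)(=O)=O
Why: Chemoselective sulfonylation should tosylate the primary hydroxyl while the hindered tertiary carbinol stays free, and no bond to either stereocenter is involved.

**Step 6**
Reactants: 9 (R)-citronellol
Product: 10 (6R)-8-bromo-2,6-dimethyloct-2-ene [(R)-citronellyl bromide]
Conditions: CBr4, PPh3, CH2Cl2, 0 °C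
Reagents that add atoms: carbon tetrabromide, BrC(Br)(Br)Br
Why: In the Appel reaction bromide displaces the oxyphosphonium group by SN2 at the primary carbon, which should leave the methyl-bearing stereocenter and the trisubstituted alkene untouched.

**Step 7**
Reactants: 8 (2S,6R)-8-(2-bromo-5-methoxy-3-methylphenyl)-6-hydroxy-2,6-dimethyloctyl 4-methylbenzenesulfonate; 10 (R)-citronellyl bromide
Product: 12 (3R,7R,11S)-1-(2-bromo-5-methoxy-3-methylphenyl)-3,7,11,15-tetramethylhexadec-14-en-3-ol, via (R)-citronellylmagnesium bromide 11 (not isolated)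
Conditions: 10 (3 equiv), Mg, THF, 40 °C; then 8, Li2CuCl4 (5 mol %), THF, −78 °C to 0 °C; H2O quench
Reagents that add atoms: none
Why: Kochi-type copper-catalyzed coupling of a primary alkyl Grignard reagent with a primary tosylate should form C5'–C6' by displacement at a non-stereogenic carbon, so both flanking methyl stereocenters are carried through; the first equivalent of Grignard reagent only deprotonates the tertiary hydroxyl, and the doubly ortho-substituted aryl bromide should not undergo exchange at these temperatures.

**Step 8**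
Reactants: 12 (3R,7R,11S)-1-(2-bromo-5-methoxy-3-methylphenyl)-3,7,11,15-tetramethylhexadec-14-en-3-ol
Product: 13 (2R)-6-methoxy-2,8-dimethyl-2-[(4R,8S)-4,8,12-trimethyltridec-11-en-1-yl]-3,4-dihydro-2H-chromene
Conditions: Pd(OAc)2 (3 mol %), rac-2-(di-tert-butylphosphino)-1,1'-binaphthyl (4 mol %), Cs2CO3 (1.5 equiv), toluene, 80 °C
Reagents that add atoms: none
Why: Zerovalent palladium, formed in situ from Pd(OAc)2 and the bulky electron-rich phosphine, should insert into the C8a–Br bond, the cesium alkoxide of the tertiary carbinol should then replace bromide on palladium to give a seven-membered oxapalladacycle (Pd, C8a, C4a, C4, C3, C2, O), and C–O reductive elimination should release the chroman. The closest known reaction type is the intramolecular Buchwald–Hartwig etherification of aryl halides with tertiary alcohols, which is established for 2,2-disubstituted chromans. The six-membered dihydropyran ring is closed at O1–C8a by reductive elimination from that palladacycle, that is, through the aryl C–O bond and not through C2–O. No stereocenter is created: the C2–O bond inherited from linalool is never broken, so the (2R) configuration is carried through unchanged. The step needs C–O reductive elimination to be faster than hydrodebromination; the substrate favors this because the alkoxide carbon bears no hydrogen (no β-hydride source), the only alkene is remote and trisubstituted, and the short tether holds the oxygen next to the hindered arylpalladium center.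

**Step 9**
Reactants: 13 (2R)-6-methoxy-2,8-dimethyl-2-[(4R,8S)-4,8,12-trimethyltridec-11-en-1-yl]-3,4-dihydro-2H-chromene
Product: 14 (2R)-2,8-dimethyl-2-[(4R,8S)-4,8,12-trimethyltridec-11-en-1-yl]-3,4-dihydro-2H-chromen-6-ol (target)
Conditions: NaSEt (5 equiv), DMF, 130 °C, argon; then 1 M HCl
Reagents that add atoms: none
Why: In this nucleophilic O-demethylation ethanethiolate should attack the unhindered O–CH3 carbon by SN2 and release the C6 phenoxide, whereas the chroman ether carbon C2 is tertiary and the isolated trisubstituted alkene is inert to thiolate.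

**Compound list**
1 | (R)-linalool, (3R)-3,7-dimethylocta-1,6-dien-3-ol | CC(C)=CCC[C@](O)(C)C=C | starting material
2 | 1-bromo-3-methoxy-5-methylbenzene | COc1cc(C)cc(Br)c1 | starting material
3 | 9-[(3S)-3-hydroxy-3,7-dimethyloct-6-en-1-yl]-9-borabicyclo[3.3.1]nonane (descriptor changes by CIP ranking only) | CC(C)=CCC[C@](O)(C)CCB1C2CCCC1CCC2 | intermediate (not isolated)
4 | (3R)-1-(3-methoxy-5-methylphenyl)-3,7-dimethyloct-6-en-3-ol | CC(C)=CCC[C@](O)(C)CCc1cc(C)cc(OC)c1 | intermediate
5 | (2E,6R)-8-(3-methoxy-5-methylphenyl)-2,6-dimethyloct-2-ene-1,6-diol | OC/C(C)=C/CC[C@](O)(C)CCc1cc(C)cc(OC)c1 | intermediate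
6 | (2S,6R)-8-(3-methoxy-5-methylphenyl)-2,6-dimethyloctane-1,6-diol | OC[C@@H](C)CCC[C@](O)(C)CCc1cc(C)cc(OC)c1 | intermediate
7 | (2S,6R)-8-(2-bromo-5-methoxy-3-methylphenyl)-2,6-dimethyloctane-1,6-diol | OC[C@@H](C)CCC[C@](O)(C)CCc1cc(OC)cc(C)c1Br | intermediate
8 | (2S,6R)-8-(2-bromo-5-methoxy-3-methylphenyl)-6-hydroxy-2,6-dimethyloctyl 4-methylbenzenesulfonate | Cc1ccc(cc1)S(=O)(=O)OC[C@@H](C)CCC[C@](O)(C)CCc1cc(OC)cc(C)c1Br | intermediate
9 | (R)-citronellol, (3R)-3,7-dimethyloct-6-en-1-ol | CC(C)=CCC[C@@H](C)CCO | starting material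
10 | (R)-citronellyl bromide, (6R)-8-bromo-2,6-dimethyloct-2-ene | CC(C)=CCC[C@@H](C)CCBr | intermediate
11 | (R)-citronellylmagnesium bromide, [(3R)-3,7-dimethyloct-6-en-1-yl]magnesium bromide | CC(C)=CCC[C@@H](C)CC[Mg]Br | intermediate (not isolated)
12 | (3R,7R,11S)-1-(2-bromo-5-methoxy-3-methylphenyl)-3,7,11,15-tetramethylhexadec-14-en-3-ol | CC(C)=CCC[C@@H](C)CCC[C@@H](C)CCC[C@](O)(C)CCc1cc(OC)cc(C)c1Br | intermediate
13 | (2R)-6-methoxy-2,8-dimethyl-2-[(4R,8S)-4,8,12-trimethyltridec-11-en-1-yl]-3,4-dihydro-2H-chromene | CC(C)=CCC[C@@H](C)CCC[C@@H](C)CCC[C@]1(C)CCc2cc(OC)cc(C)c2O1 | intermediate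
14 | (2R)-2,8-dimethyl-2-[(4R,8S)-4,8,12-trimethyltridec-11-en-1-yl]-3,4-dihydro-2H-chromen-6-ol | CC(C)=CCC[C@@H](C)CCC[C@@H](C)CCC[C@]1(C)CCc2cc(O)cc(C)c2O1 | target

**Step count**
Total: 9 steps. Longest linear sequence: 8 steps (steps 1–5 and 7–9 from (R)-linalool); step 6 is the one-step side branch.

**Steps most likely to fail**

Step 8. C–O reductive elimination from the congested, electron-rich arylpalladium alkoxide may be too slow, so that reduction of the C8a–Br bond or β-carbon fragmentation of the alkoxide takes over. The fallback forms the same O1–C8a bond with copper, a pathway that has no palladium hydride route. It sets out from 12: a copper-catalyzed aromatic halogen exchange (CuI, NaI, trans-N,N'-dimethylcyclohexane-1,2-diamine, dioxane, 110 °C) would give (3R,7R,11S)-1-(2-iodo-5-methoxy-3-methylphenyl)-3,7,11,15-tetramethylhexadec-14-en-3-ol F1. An Ullmann-type intramolecular etherification through a monovalent copper alkoxide (CuI, 3,4,7,8-tetramethyl-1,10-phenanthroline, Cs2CO3, toluene, 110 °C) would then close the ring and rejoin the route at 13, again with the C2–O bond untouched.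

Step 3. Hydrogen delivery to the allylic alcohol may show insufficient or reversed facial discrimination, giving C4' epimers that could not be separated downstream. The fallback moves the hydrogenation to the carboxylic acid oxidation level, where the tiglic acid substrate class has a well-established sense of induction. It sets out from 5: MnO2 (CH2Cl2, rt) would give (2E,6R)-6-hydroxy-8-(3-methoxy-5-methylphenyl)-2,6-dimethyloct-2-enal F2. Pinnick oxidation (NaClO2, NaH2PO4, 2-methyl-2-butene, t-BuOH/H2O) would give (2E,6R)-6-hydroxy-8-(3-methoxy-5-methylphenyl)-2,6-dimethyloct-2-enoic acid F3. Carboxylate-directed hydrogenation (Ru(OAc)2[(S)-BINAP], H2 100 atm, MeOH) would give (2S,6R)-6-hydroxy-8-(3-methoxy-5-methylphenyl)-2,6-dimethyloctanoic acid F4, and LiAlH4 (THF, 0 °C to rt) would reduce it to the diol, rejoining the route at 6.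

Step 7. Displacement at the β-branched tosylate may be sluggish and compete with exchange or metalation at the aryl bromide and with homocoupling of the Grignard reagent. The fallback builds C5'–C6' by olefination and selective reduction. It sets out from 8: NaI (acetone, reflux) would give (3R,7S)-1-(2-bromo-5-methoxy-3-methylphenyl)-8-iodo-3,7-dimethyloctan-3-ol F5. PPh3 (MeCN, reflux) would give [(2S,6R)-8-(2-bromo-5-methoxy-3-methylphenyl)-6-hydroxy-2,6-dimethyloctyl]triphenylphosphonium iodide F6. Wittig reaction (NaN(SiMe3)2 2.1 equiv, THF, −78 °C) with commercial (R)-citronellal (CC(C)=CCC[C@@H](C)CC=O) would give (3R,7S,8Z,11R)-1-(2-bromo-5-methoxy-3-methylphenyl)-3,7,11,15-tetramethylhexadeca-8,14-dien-3-ol F7. Diimide (2-nitrobenzenesulfonyl hydrazide, Et3N, CH2Cl2, rt) should reduce only the 1,2-disubstituted alkene, sparing the trisubstituted alkene and the aryl bromide, and rejoin the route at 12.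

**Further compounds**
F1 | step 8 | (3R,7R,11S)-1-(2-iodo-5-methoxy-3-methylphenyl)-3,7,11,15-tetramethylhexadec-14-en-3-ol | CC(C)=CCC[C@@H](C)CCC[C@@H](C)CCC[C@](O)(C)CCc1cc(OC)cc(C)c1I
F2 | step 3 | (2E,6R)-6-hydroxy-8-(3-methoxy-5-methylphenyl)-2,6-dimethyloct-2-enal | O=C/C(C)=C/CC[C@](O)(C)CCc1cc(C)cc(OC)c1
F3 | step 3 | (2E,6R)-6-hydroxy-8-(3-methoxy-5-methylphenyl)-2,6-dimethyloct-2-enoic acid | OC(=O)/C(C)=C/CC[C@](O)(C)CCc1cc(C)cc(OC)c1
F4 | step 3 | (2S,6R)-6-hydroxy-8-(3-methoxy-5-methylphenyl)-2,6-dimethyloctanoic acid | OC(=O)[C@@H](C)CCC[C@](O)(C)CCc1cc(C)cc(OC)c1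
F5 | step 7 | (3R,7S)-1-(2-bromo-5-methoxy-3-methylphenyl)-8-iodo-3,7-dimethyloctan-3-ol | IC[C@@H](C)CCC[C@](O)(C)CCc1cc(OC)cc(C)c1Br
F6 | step 7 | [(2S,6R)-8-(2-bromo-5-methoxy-3-methylphenyl)-6-hydroxy-2,6-dimethyloctyl]triphenylphosphonium iodide | c1ccccc1[P+](c1ccccc1)(c1ccccc1)C[C@@H](C)CCC[C@](O)(C)CCc1cc(OC)cc(C)c1Br.[I-]
F7 | step 7 | (3R,7S,8Z,11R)-1-(2-bromo-5-methoxy-3-methylphenyl)-3,7,11,15-tetramethylhexadeca-8,14-dien-3-ol | CC(C)=CCC[C@@H](C)C/C=C\[C@@H](C)CCC[C@](O)(C)CCc1cc(OC)cc(C)c1Br
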